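The numbers of this flask were chosen freely, and the outcome is calculated.

I began from the leftover: how much electrophile stays over when the nucleophile can also be spent on itself?

| flask | electrophile | nucleophile | time |
|---|---|---|---|
| spring | 2.0 mM | 1.10 equiv | 2.0 min |
| dawn | 2.0 mM | 2.10 equiv | 2.0 min |

- part of the electrophile that has reacted at the end, spring
- part of the electrophile that has reacted at the end, dawn
- what raising the equivalents of nucleophile from its lowest to its highest value here does to the part of the electrophile that has reacted (changes below 5 percentage points count as none) (it rises / it falls / no change)

    electrophile + nucleophile → acid set free + target (k1 = 39 M⁻¹ s⁻¹)
    nucleophile + acid set free ⇌ protonated nucleophile, settled at all times (K2 = 8600 M⁻¹)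
    2 nucleophile → self-condensation product (k3 = 170 M⁻¹ s⁻¹)
    nucleophile ⇌ dormant form (K4 = 0.40, k4 = 1.0 s⁻¹)
    acid set free + target → side product (k5 = 5.5 M⁻¹ s⁻¹)

Each turn with electrophile costs one nucleophile and each self-condensation costs two, so with electrophile as charged the two steps take equal amounts when free nucleophile stands at 0.229 mM; I called this the even-split level, the electrophile times its rate constant over twice the self-condensation constant. With the dormant form at balance, free nucleophile starts near 1.57 mM in spring and 3.00 mM at dawn, which at dawn is 13.1 times the level.

Following the split down, with acid set aside, gives the electrophile reacted as 1.40 times the level times the natural log of one plus start over level. Electrophile held as charged gave my upper marks, 33.1% for spring and 42.5% for dawn. Electrophile held at what those marks leave gave my lower marks, 26.0% and 29.3%. The mean electrophile gave 29.8% and 36.3%, the figures I committed to. With acid left out, these marks bound the split and are not strict walls.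

The forecast said 34% and 43%, with ranges 31% to 37% and 39% to 47%, and of the part reacted on raising the equivalents: it rises, on the ground that self-condensation “burns most of the nucleophile”. Both its values stand slightly higher than my upper marks. The simulation gave 33.4% for spring and 41.7% for dawn, and of the part reacted on raising the equivalents: it rises, by 8.3 percentage points; spring lies just higher than my upper mark, dawn just lower, and both lie within the forecast's ranges.

At dawn self-condensation had 95% of its turnover up to 2.0 min behind it by 0.200 min, while the target step reached the midpoint of its own turnover at 0.103 min. By 1.00 min free nucleophile, the limiting reagent, stood at 0.0461 mM, lower than the level of 0.144 mM reckoned for the electrophile then present, and the step from acid and target had 36% of its turnover behind it. The neighbour of dawn charged with 0.80 mM of electrophile has level 0.0918 mM and start 1.20 mM, which keeps the upper mark at 42.5%, and it reacted to 36.9%.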